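**Retrosynthetic overview**
1. Target 12 ⇒ the pyrone ring of the apigenin half is removed last: Mentzer annulation of β-ketoester 11 onto the free phloroglucinol ring of 10.
2. 10 ⇒ perbenzylated 3-arylflavone 9 ⇒ Baker–Venkataraman rearrangement and cyclodehydration of deoxybenzoin 7, whose single ortho 4-methoxybenzoate supplies C2 and ring B of the acacetin half.
3. Key disconnection, the inter-flavone C3–C6'' bond (the CH2–aryl bond of 7): a hypervalent-iodine enolonium of aryl methyl ketone 3 (an α-keto cation equivalent) plus 1,3,5-tris(benzyloxy)benzene 5, joining two carbons that are both natively nucleophilic.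
4. Ring order: ring C of the acacetin half (step 4), then ring C of the apigenin half (step 6); both A rings and both B rings are bought.

Assumption: the SMILES has no stereocentre and no descriptor for the hindered biaryl axis, so the target is made as the constitution given; 1, 5 and 11 are taken as catalogue compounds.

**Route**

Step 1
Reactants: 1 1-[2,4-bis(benzyloxy)-6-hydroxyphenyl]ethan-1-one; 2 4-methoxybenzoyl chloride (1.2 equiv)
Product: 3 2-acetyl-3,5-bis(benzyloxy)phenyl 4-methoxybenzoate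
Conditions: pyridine, DMAP (0.1 equiv), CH2Cl2, 0 °C → rt
Reagents that add atoms: none
Why: Pyridine/DMAP O-aroylation (Einhorn-type Schotten–Baumann esterification) of the one free, chelated phenol places the future C2 and ring-B carbons on the ortho oxygen for the later O→C transfer, while the two benzyl ethers already present leave with the other benzyl groups in step 5.

Step 2
Reactants: 3 2-acetyl-3,5-bis(benzyloxy)phenyl 4-methoxybenzoate
Product: 4 3,5-bis(benzyloxy)-2-[1-(trimethylsilyloxy)ethenyl]phenyl 4-methoxybenzoate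
Conditions: TMSOTf (1.3 equiv), Et3N (1.6 equiv), CH2Cl2, 0 °C → rt; cold aq NaHCO3 wash, used crude
Reagents that add atoms: trimethylsilyl trifluoromethanesulfonate (TMSOTf), C[Si](C)(C)OS(=O)(=O)C(F)(F)F
Why: Soft enolisation with silyl triflate and amine gives the terminal trimethylsilyl enol ether without ever forming a free enolate, so no premature Baker–Venkataraman acyl transfer or ester cleavage occurs.

Step 3
Reactants: 4 3,5-bis(benzyloxy)-2-[1-(trimethylsilyloxy)ethenyl]phenyl 4-methoxybenzoate (1.1 equiv); 5 1,3,5-tris(benzyloxy)benzene (2.5 equiv, excess recovered)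
Product: 7 3,5-bis(benzyloxy)-2-{[2,4,6-tris(benzyloxy)phenyl]acetyl}phenyl 4-methoxybenzoate, via enolonium species 6 (not isolated)
Conditions: PhI(OH)OTs (1.0 equiv), BF3·OEt2 (1.2 equiv), CH2Cl2, −78 °C, 10 min; then 5, −78 → −20 °C; aq NaHCO3
Reagents that add atoms: none
Why: Proposed new method: the silyl enol ether attacks BF3-activated PhI(OH)OTs at −78 °C, far faster than any arene does, to give the O-bound trivalent-iodine enolate 6, whose CH2 terminus is an α-keto cation equivalent (iodobenzene as hypernucleofuge) that is captured at carbon by the threefold-symmetric, strongly nucleophilic trialkoxybenzene 5 in a Friedel–Crafts-type SN2′ displacement, the closest known reaction type being the metal-free α-arylation of ketones through preformed hypervalent-iodine enolonium species with indoles, pyrroles and other π-nucleophiles; the ketone's own ring carries the electron-withdrawing enolonium carbon and an aroyloxy group and is outcompeted by the excess of 5, all positions of 5 are equivalent, and 5 never meets free oxidant because 6 is formed first.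

Step 4
Reactants: 7 3,5-bis(benzyloxy)-2-{[2,4,6-tris(benzyloxy)phenyl]acetyl}phenyl 4-methoxybenzoate
Product: 9 5,7-bis(benzyloxy)-2-(4-methoxyphenyl)-3-[2,4,6-tris(benzyloxy)phenyl]-4H-chromen-4-one, via Baker–Venkataraman diketone 8 (not isolated)
Conditions: LiN(SiMe3)2 (2.2 equiv), THF, −78 → 0 °C; then HCl (4 M in dioxane), MeOH, 40 °C
Reagents that add atoms: none
Why: Baker–Venkataraman rearrangement (intramolecular Claisen transfer of the ortho 4-methoxybenzoyl group to the benzylic lithium enolate), then mild acid cyclodehydration of the 2-hydroxyaryl 1,3-diketone to the 2,3-diarylchromone; the benzyl ethers tolerate both stages and keep the flanking oxygens of the tribenzyloxyphenyl ring etherified so that no benzofuran can form.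

Step 5
Reactants: 9 5,7-bis(benzyloxy)-2-(4-methoxyphenyl)-3-[2,4,6-tris(benzyloxy)phenyl]-4H-chromen-4-one
Product: 10 5,7-dihydroxy-2-(4-methoxyphenyl)-3-(2,4,6-trihydroxyphenyl)-4H-chromen-4-one
Conditions: H2 (1 atm), Pd/C (10 wt%), THF–MeOH, rt
Reagents that add atoms: none
Why: Catalytic hydrogenolysis of all five aryl benzyl ethers over palladium on carbon; the aryl methyl ether and the hindered tetrasubstituted chromone C2=C3 bond are inert under these conditions.

Step 6
Reactants: 10 5,7-dihydroxy-2-(4-methoxyphenyl)-3-(2,4,6-trihydroxyphenyl)-4H-chromen-4-one; 11 ethyl 3-(4-hydroxyphenyl)-3-oxopropanoate (2 equiv)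
Product: 12 5,7-dihydroxy-6-[5,7-dihydroxy-2-(4-methoxyphenyl)-4-oxo-4H-chromen-3-yl]-2-(4-hydroxyphenyl)-4H-chromen-4-one (target)
Conditions: Ph2O, 240 °C (microwave), 20 min, Ar
Reagents that add atoms: none
Why: Mentzer pyrone synthesis (thermal Simonis-type annulation): the aroylketene released from 11 C-acylates one of the two equivalent CH positions of the free phloroglucinol ring, which is far more nucleophilic than the carbonyl-deactivated ring A of the acacetin half, and cyclodehydration through the unhindered hydroxyl remote from the bulky chromonyl group (the preference seen when C-substituted phloroglucinol ketones close to 6-substituted flavonoids) gives the 6-linked biflavone with no stereocentre created.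

**Compound list**
1 | 1-[2,4-bis(benzyloxy)-6-hydroxyphenyl]ethan-1-one | CC(=O)c1c(O)cc(OCc2ccccc2)cc1OCc1ccccc1 | starting material
2 | 4-methoxybenzoyl chloride | COc1ccc(cc1)C(Cl)=O | starting material
3 | 2-acetyl-3,5-bis(benzyloxy)phenyl 4-methoxybenzoate | CC(=O)c1c(OC(=O)c2ccc(OC)cc2)cc(OCc2ccccc2)cc1OCc1ccccc1 | intermediate
4 | 3,5-bis(benzyloxy)-2-[1-(trimethylsilyloxy)ethenyl]phenyl 4-methoxybenzoate | C=C(O[Si](C)(C)C)c1c(OC(=O)c2ccc(OC)cc2)cc(OCc2ccccc2)cc1OCc1ccccc1 | intermediate
5 | 1,3,5-tris(benzyloxy)benzene | c1ccc(cc1)COc1cc(OCc2ccccc2)cc(OCc2ccccc2)c1 | starting material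
6 | enolonium species, 3,5-bis(benzyloxy)-2-{1-[phenyl(tosyloxy)iodanyloxy]ethenyl}phenyl 4-methoxybenzoate | C=C(OI(c1ccccc1)OS(=O)(=O)c1ccc(C)cc1)c1c(OC(=O)c2ccc(OC)cc2)cc(OCc2ccccc2)cc1OCc1ccccc1 | intermediate
7 | 3,5-bis(benzyloxy)-2-{[2,4,6-tris(benzyloxy)phenyl]acetyl}phenyl 4-methoxybenzoate | O=C(Cc1c(OCc2ccccc2)cc(OCc2ccccc2)cc1OCc1ccccc1)c1c(OC(=O)c2ccc(OC)cc2)cc(OCc2ccccc2)cc1OCc1ccccc1 | intermediate
8 | 1-[2,4-bis(benzyloxy)-6-hydroxyphenyl]-3-(4-methoxyphenyl)-2-[2,4,6-tris(benzyloxy)phenyl]propane-1,3-dione | COc1ccc(cc1)C(=O)C(c1c(OCc2ccccc2)cc(OCc2ccccc2)cc1OCc1ccccc1)C(=O)c1c(O)cc(OCc2ccccc2)cc1OCc1ccccc1 | intermediate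
9 | 5,7-bis(benzyloxy)-2-(4-methoxyphenyl)-3-[2,4,6-tris(benzyloxy)phenyl]-4H-chromen-4-one | COc1ccc(cc1)-c1oc2cc(OCc3ccccc3)cc(OCc3ccccc3)c2c(=O)c1-c1c(OCc2ccccc2)cc(OCc2ccccc2)cc1OCc1ccccc1 | intermediate
10 | 5,7-dihydroxy-2-(4-methoxyphenyl)-3-(2,4,6-trihydroxyphenyl)-4H-chromen-4-one | COc1ccc(cc1)-c1oc2cc(O)cc(O)c2c(=O)c1-c1c(O)cc(O)cc1O | intermediate
11 | ethyl 3-(4-hydroxyphenyl)-3-oxopropanoate | CCOC(=O)CC(=O)c1ccc(O)cc1 | starting material
12 | 5,7-dihydroxy-6-[5,7-dihydroxy-2-(4-methoxyphenyl)-4-oxo-4H-chromen-3-yl]-2-(4-hydroxyphenyl)-4H-chromen-4-one | COc1ccc(-c2oc3cc(O)cc(O)c3c(=O)c2-c2c(O)cc3oc(-c4ccc(O)cc4)cc(=O)c3c2O)cc1 | target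

**Totals**
Total step count: 6. Longest linear sequence: 6 (1 → 3 → 4 → 7 → 9 → 10 → 12; 2, 5 and 11 are bought).

**Steps most likely to fail, with fallbacks**

Step 3 (enolonium arylation). The risk is that 6 collapses to the α-tosyloxy ketone, or is attacked by the benzyloxy-bearing ring of a second molecule of 4, before 5 attacks at carbon. The fallback keeps the same bond but makes the arene the organometallic partner. From 4, NBS (THF, −78 °C) gives the α-bromoketone 3,5-bis(benzyloxy)-2-(bromoacetyl)phenyl 4-methoxybenzoate F1. From 5, NBS (MeCN, 0 °C) gives 2-bromo-1,3,5-tris(benzyloxy)benzene F2, which n-BuLi (THF, −78 °C) and then ZnCl2 convert into [2,4,6-tris(benzyloxy)phenyl]zinc chloride F3. A Negishi-type coupling of F1 with F3 (NiCl2(dme), 4,4′-di-tert-butyl-2,2′-bipyridine, THF–DMA, 0 °C) is base-free, so the ester is untouched, and it returns to 7.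

Step 4 (Baker–Venkataraman transfer and ring closure). The risk is that congestion at the benzylic enolate, flanked by two di-ortho-substituted rings, slows the O→C aroyl transfer so that only ester cleavage is seen. The fallback builds ring C by aldol chemistry instead of Claisen chemistry. From 7, K2CO3 (0.2 equiv) in MeOH–THF removes the ester to give 1-[2,4-bis(benzyloxy)-6-hydroxyphenyl]-2-[2,4,6-tris(benzyloxy)phenyl]ethan-1-one F4. Condensation of F4 with 4-methoxybenzaldehyde (pyrrolidine, EtOH, reflux; Knoevenagel then oxa-Michael) gives 5,7-bis(benzyloxy)-2-(4-methoxyphenyl)-3-[2,4,6-tris(benzyloxy)phenyl]chroman-4-one F5 as a racemic cis/trans mixture whose stereocentres are erased in the next operation. Dehydrogenation with I2 in pyridine at 90 °C returns to 9.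

Step 6 (Mentzer annulation). The risk is that closure through a hydroxyl flanking the biaryl bond gives the 8-linked isomer, and 240 °C is harsh for a hexaphenol. The fallback uses a stepwise, reversible closure. From 10, Friedel–Crafts acylation of the free phloroglucinol ring with (E)-4-hydroxycinnamic acid in BF3·OEt2 (80 °C) gives the chalcone 5,7-dihydroxy-2-(4-methoxyphenyl)-3-{2,4,6-trihydroxy-3-[(E)-3-(4-hydroxyphenyl)prop-2-enoyl]phenyl}-4H-chromen-4-one F6. NaOAc in refluxing EtOH closes it to the 6-linked flavanone 5,7-dihydroxy-6-[5,7-dihydroxy-2-(4-methoxyphenyl)-4-oxo-4H-chromen-3-yl]-2-(4-hydroxyphenyl)chroman-4-one F7 (racemic). Any 8-linked flavanone 5,7-dihydroxy-8-[5,7-dihydroxy-2-(4-methoxyphenyl)-4-oxo-4H-chromen-3-yl]-2-(4-hydroxyphenyl)chroman-4-one F8 is reopened to F6 with aq KOH and recycled through the chalcone–flavanone equilibrium. I2 in pyridine at 90 °C dehydrogenates F7 and so comes back to the route at 12.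

**Further compounds**
F1 | step 3 | 3,5-bis(benzyloxy)-2-(bromoacetyl)phenyl 4-methoxybenzoate | BrCC(=O)c1c(OC(=O)c2ccc(OC)cc2)cc(OCc2ccccc2)cc1OCc1ccccc1
F2 | step 3 | 2-bromo-1,3,5-tris(benzyloxy)benzene | Brc1c(OCc2ccccc2)cc(OCc2ccccc2)cc1OCc1ccccc1
F3 | step 3 | [2,4,6-tris(benzyloxy)phenyl]zinc chloride | Cl[Zn]c1c(OCc2ccccc2)cc(OCc2ccccc2)cc1OCc1ccccc1
F4 | step 4 | 1-[2,4-bis(benzyloxy)-6-hydroxyphenyl]-2-[2,4,6-tris(benzyloxy)phenyl]ethan-1-one | O=C(Cc1c(OCc2ccccc2)cc(OCc2ccccc2)cc1OCc1ccccc1)c1c(O)cc(OCc2ccccc2)cc1OCc1ccccc1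
F5 | step 4 | 5,7-bis(benzyloxy)-2-(4-methoxyphenyl)-3-[2,4,6-tris(benzyloxy)phenyl]chroman-4-one (racemic cis/trans mixture) | COc1ccc(cc1)C1Oc2cc(OCc3ccccc3)cc(OCc3ccccc3)c2C(=O)C1c1c(OCc2ccccc2)cc(OCc2ccccc2)cc1OCc1ccccc1
F6 | step 6 | 5,7-dihydroxy-2-(4-methoxyphenyl)-3-{2,4,6-trihydroxy-3-[(E)-3-(4-hydroxyphenyl)prop-2-enoyl]phenyl}-4H-chromen-4-one | COc1ccc(cc1)-c1oc2cc(O)cc(O)c2c(=O)c1-c1c(O)cc(O)c(C(=O)/C=C/c2ccc(O)cc2)c1O
F7 | step 6 | 5,7-dihydroxy-6-[5,7-dihydroxy-2-(4-methoxyphenyl)-4-oxo-4H-chromen-3-yl]-2-(4-hydroxyphenyl)chroman-4-one (racemic) | COc1ccc(cc1)-c1oc2cc(O)cc(O)c2c(=O)c1-c1c(O)cc2OC(CC(=O)c2c1O)c1ccc(O)cc1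
F8 | step 6 | 5,7-dihydroxy-8-[5,7-dihydroxy-2-(4-methoxyphenyl)-4-oxo-4H-chromen-3-yl]-2-(4-hydroxyphenyl)chroman-4-one (racemic) | COc1ccc(cc1)-c1oc2cc(O)cc(O)c2c(=O)c1-c1c(O)cc(O)c2C(=O)CC(Oc12)c1ccc(O)cc1
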